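**Retrosynthetic overview**
1. (S)-Sargachromenol ⇐ its methyl ester ⇐ (S)-6-hydroxychroman-4-one ester: C3=C4 comes from C4=O by reduction and dehydration, and ester hydrolysis is the last step.
2. Chroman-4-one ⇐ 2-acetyl-6-methylhydroquinone + C19 methyl ketone by an intermolecular crossed aldol condensation (Kabbe), which forms C2–C3 and then closes O1–C2 by oxa-Michael addition. The pyran ring is the only ring formed; the arene is bought.
3. C2 forms racemic in that ring closure; the (S)-enantiomer is taken by chiral-phase resolution of the chromanone.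
4. C19 keto ester ⇐ (4E)-keto aldehyde + homoprenyl-substituted trifluoroethyl phosphonate (Still–Gennari, sets the 2Z enoate); keto aldehyde ⇐ (E)-geranylacetone by terminal bromohydrin, epoxide and periodate cleavage.
5. Acetophenone ⇐ 4-methoxy-2-methylphenol by ortho-acylation and demethylation.

Assumption: (E)-geranylacetone is bought as the geometrically pure (5E) grade; I know of no dependable enantioselective version of the ring-forming condensation for a 2-methyl-2-alkyl centre, so the (S)-enantiomer is secured by resolution in step 9.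

**Step 1**
Reactants: 1 4-methoxy-2-methylphenol
Product: 2 1-(2-hydroxy-5-methoxy-3-methylphenyl)ethan-1-one
Conditions: AcOH, BF3·OEt2 (3 equiv), 90 °C; then H2O, NaOAc, 60 °C
Reagents that add atoms: acetic acid, CC(=O)O
Why: Friedel–Crafts ortho-acylation (equivalently O-acylation then Fries rearrangement) under BF3, in which the para position is blocked by OMe and one ortho position by methyl, so the acetyl group can only enter the remaining ortho position.

**Step 2**
Reactants: 2 1-(2-hydroxy-5-methoxy-3-methylphenyl)ethan-1-one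
Product: 3 1-(2,5-dihydroxy-3-methylphenyl)ethan-1-one
Conditions: BBr3 (2.5 equiv), CH2Cl2, −78 °C → rt; then H2O
Reagents that add atoms: none
Why: Lewis-acid aryl methyl ether cleavage, in which BBr3 complexes the ether oxygen and bromide removes the methyl group by SN2 while the acetyl group and ring are untouched.

**Step 3**
Reactants: 4 methyl 2-[bis(2,2,2-trifluoroethoxy)phosphoryl]acetate; 5 5-bromo-2-methylpent-2-ene
Product: 7 methyl 2-[bis(2,2,2-trifluoroethoxy)phosphoryl]-6-methylhept-5-enoate (racemic), via sodium phosphonoacetate carbanion 6 (not isolated)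
Conditions: 4 (1.1 equiv), NaH (1.0 equiv), DMF, 0 °C; then 5, NaI (0.1 equiv), 50 °C
Reagents that add atoms: none
Why: C-alkylation of a stabilised phosphonoacetate carbanion by SN2 on the primary homoallylic bromide (iodide-assisted), with monoalkylation favoured by the slight excess of 4; the racemic α-centre is destroyed in step 7.

**Step 4**
Reactants: 8 (5E)-6,10-dimethylundeca-5,9-dien-2-one ((E)-geranylacetone)
Product: 9 (5E)-9-bromo-10-hydroxy-6,10-dimethylundec-5-en-2-one (racemic)
Conditions: NBS (1.05 equiv), THF/H2O 3:1, 0 °C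
Reagents that add atoms: N-bromosuccinimide, O=C1CCC(=O)N1Br; water, O
Why: Van Tamelen terminal bromohydrin formation, in which the bromonium ion forms preferentially at the exposed terminal trisubstituted alkene in aqueous THF and water opens it at the tertiary carbon; the racemic secondary centre is excised in step 6.

**Step 5**
Reactants: 9 (5E)-9-bromo-10-hydroxy-6,10-dimethylundec-5-en-2-one
Product: 10 (5E)-8-(3,3-dimethyloxiran-2-yl)-6-methyloct-5-en-2-one (racemic)
Conditions: K2CO3, MeOH, rt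
Reagents that add atoms: none
Why: Intramolecular Williamson-type SN2 closure of the bromohydrin alkoxide gives the terminal epoxide without touching the methyl ketone.

**Step 6**
Reactants: 10 (5E)-8-(3,3-dimethyloxiran-2-yl)-6-methyloct-5-en-2-one
Product: 11 (4E)-4-methyl-8-oxonon-4-enal
Conditions: H5IO6 (1.2 equiv), THF/Et2O, 0 °C
Reagents that add atoms: none
Why: Periodic acid cleavage of the epoxide (hydrolytic opening to the glycol, then Malaprade C–C scission) removes the terminal carbon as acetone and leaves the aldehyde, whose oxygen is the former epoxide oxygen, with the (E)-alkene and ketone intact.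

**Step 7**
Reactants: 7 methyl 2-[bis(2,2,2-trifluoroethoxy)phosphoryl]-6-methylhept-5-enoate; 11 (4E)-4-methyl-8-oxonon-4-enal
Product: 13 methyl (2Z,6E)-6-methyl-2-(4-methylpent-3-en-1-yl)-10-oxoundeca-2,6-dienoate, via potassium phosphonate carbanion 12 (not isolated)
Conditions: 7 (1.1 equiv), KN(SiMe3)2 (1.05 equiv), 18-crown-6, THF, −78 °C; then 11, −78 °C
Reagents that add atoms: none
Why: Still–Gennari variant of the Horner–Wadsworth–Emmons olefination, in which the electron-poor trifluoroethyl phosphonate with crown-complexed potassium eliminates quickly from the kinetic adduct to give the (Z)-trisubstituted enoate (ester cis to the chain), the aldehyde reacting far faster than the methyl ketone at −78 °C.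

**Step 8**
Reactants: 3 1-(2,5-dihydroxy-3-methylphenyl)ethan-1-one; 13 methyl (2Z,6E)-6-methyl-2-(4-methylpent-3-en-1-yl)-10-oxoundeca-2,6-dienoate
Product: 15 methyl (2Z,6E)-9-[(2RS)-6-hydroxy-2,8-dimethyl-4-oxo-3,4-dihydro-2H-chromen-2-yl]-6-methyl-2-(4-methylpent-3-en-1-yl)nona-2,6-dienoate (racemic), via open-chain aryl enone 14 (not isolated)
Conditions: 3 (1.0 equiv), 13 (1.1 equiv), pyrrolidine (1.5 equiv), MeOH, 3 Å molecular sieves, 45 °C, Ar
Reagents that add atoms: none
Why: Kabbe chromanone synthesis, an intermolecular crossed aldol condensation of the aryl methyl ketone with the aliphatic methyl ketone through pyrrolidine enamine/iminium activation followed by oxa-Michael closure of the ortho-phenol, which forms C2–C3 and then O1–C2 and creates C2 as a racemate because neither partner biases the ring closure.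

**Step 9**
Reactants: 15 racemic chromanone ester
Product: 16 methyl (2Z,6E)-9-[(2S)-6-hydroxy-2,8-dimethyl-4-oxo-3,4-dihydro-2H-chromen-2-yl]-6-methyl-2-(4-methylpent-3-en-1-yl)nona-2,6-dienoate
Conditions: preparative HPLC on silica-bound amylose tris(3,5-dimethylphenylcarbamate), n-hexane/2-propanol 9:1, rt; (S)-enantiomer identified by ECD
Reagents that add atoms: none
Why: Resolution of enantiomers by chromatography on a chiral stationary phase, which works here because the neutral 2,2-dialkylchroman-4-one is configurationally stable, so the only stereocentre of the target is secured as (S) at this point and no later step touches it.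

**Step 10**
Reactants: 16 (S)-chromanone ester
Product: 17 methyl (2Z,6E)-9-[(2S,4RS)-4,6-dihydroxy-2,8-dimethyl-3,4-dihydro-2H-chromen-2-yl]-6-methyl-2-(4-methylpent-3-en-1-yl)nona-2,6-dienoate
Conditions: NaBH4, MeOH, 0 °C
Reagents that add atoms: none
Why: Chemoselective borohydride 1,2-reduction of the aryl ketone in the presence of the conjugated ester and isolated alkenes; the new C4 carbinol centre forms as a mixture that is removed in step 11, and C2 is untouched.

**Step 11**
Reactants: 17 (2S,4RS)-chromanol ester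
Product: 18 methyl (2Z,6E)-9-[(2S)-6-hydroxy-2,8-dimethyl-2H-chromen-2-yl]-6-methyl-2-(4-methylpent-3-en-1-yl)nona-2,6-dienoate
Conditions: TsOH·H2O (5 mol %), toluene, 4 Å molecular sieves, 60 °C
Reagents that add atoms: none
Why: Acid-catalysed E1 dehydration through the benzylic cation stabilised by the ring oxygen, regiospecific for C3=C4 because only C3 carries β-hydrogens, with the quaternary C2 centre not involved.

**Step 12**
Reactants: 18 (S)-chromene methyl ester
Product: 20 (2Z,6E)-9-[(2S)-6-hydroxy-2,8-dimethyl-2H-chromen-2-yl]-6-methyl-2-(4-methylpent-3-en-1-yl)nona-2,6-dienoic acid ((S)-sargachromenol), via dilithium carboxylate phenoxide 19 (not isolated)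
Conditions: LiOH·H2O (4 equiv), THF/MeOH/H2O 3:1:1, 40 °C, Ar; then 1 M HCl, 0 °C
Reagents that add atoms: lithium hydroxide, [Li+].[OH-]
Why: Saponification (BAc2 ester hydrolysis) then acidification, mild and air-free so that the (Z)-enoate, the chromene and the electron-rich phenol survive and no stereocentre is affected.

**Compound list**
1 | 4-methoxy-2-methylphenol | COc1ccc(O)c(C)c1 | starting material
2 | 1-(2-hydroxy-5-methoxy-3-methylphenyl)ethan-1-one | COc1cc(C)c(O)c(C(C)=O)c1 | intermediate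
3 | 1-(2,5-dihydroxy-3-methylphenyl)ethan-1-one | CC(=O)c1cc(O)cc(C)c1O | intermediate
4 | methyl 2-[bis(2,2,2-trifluoroethoxy)phosphoryl]acetate | COC(=O)CP(=O)(OCC(F)(F)F)OCC(F)(F)F | starting material
5 | 5-bromo-2-methylpent-2-ene | CC(C)=CCCBr | starting material
6 | sodium 1-[bis(2,2,2-trifluoroethoxy)phosphoryl]-2-methoxy-2-oxoethan-1-ide | [Na+].COC(=O)[CH-]P(=O)(OCC(F)(F)F)OCC(F)(F)F | intermediate
7 | methyl 2-[bis(2,2,2-trifluoroethoxy)phosphoryl]-6-methylhept-5-enoate (racemic) | COC(=O)C(CCC=C(C)C)P(=O)(OCC(F)(F)F)OCC(F)(F)F | intermediate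
8 | (5E)-6,10-dimethylundeca-5,9-dien-2-one | CC(C)=CCC/C(C)=C/CCC(C)=O | starting material
9 | (5E)-9-bromo-10-hydroxy-6,10-dimethylundec-5-en-2-one (racemic) | CC(C)(O)C(Br)CC/C(C)=C/CCC(C)=O | intermediate
10 | (5E)-8-(3,3-dimethyloxiran-2-yl)-6-methyloct-5-en-2-one (racemic) | CC1(C)OC1CC/C(C)=C/CCC(C)=O | intermediate
11 | (4E)-4-methyl-8-oxonon-4-enal | O=CCC/C(C)=C/CCC(C)=O | intermediate
12 | potassium 2-[bis(2,2,2-trifluoroethoxy)phosphoryl]-1-methoxy-6-methyl-1-oxohept-5-en-2-ide | [K+].COC(=O)[C-](CCC=C(C)C)P(=O)(OCC(F)(F)F)OCC(F)(F)F | intermediate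
13 | methyl (2Z,6E)-6-methyl-2-(4-methylpent-3-en-1-yl)-10-oxoundeca-2,6-dienoate | CC(C)=CCC/C(=C/CC/C(C)=C/CCC(C)=O)C(=O)OC | intermediate
14 | methyl (2Z,6E)-12-(2,5-dihydroxy-3-methylphenyl)-6,10-dimethyl-2-(4-methylpent-3-en-1-yl)-12-oxododeca-2,6,10-trienoate (10E/10Z mixture) | CC(C)=CCC/C(=C/CC/C(C)=C/CCC(C)=CC(=O)c1cc(O)cc(C)c1O)C(=O)OC | intermediate
15 | methyl (2Z,6E)-9-[(2RS)-6-hydroxy-2,8-dimethyl-4-oxo-3,4-dihydro-2H-chromen-2-yl]-6-methyl-2-(4-methylpent-3-en-1-yl)nona-2,6-dienoate (racemic) | CC(C)=CCC/C(=C/CC/C(C)=C/CCC1(C)CC(=O)c2cc(O)cc(C)c2O1)C(=O)OC | intermediate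
16 | methyl (2Z,6E)-9-[(2S)-6-hydroxy-2,8-dimethyl-4-oxo-3,4-dihydro-2H-chromen-2-yl]-6-methyl-2-(4-methylpent-3-en-1-yl)nona-2,6-dienoate | CC(C)=CCC/C(=C/CC/C(C)=C/CC[C@@]1(C)CC(=O)c2cc(O)cc(C)c2O1)C(=O)OC | intermediate
17 | methyl (2Z,6E)-9-[(2S,4RS)-4,6-dihydroxy-2,8-dimethyl-3,4-dihydro-2H-chromen-2-yl]-6-methyl-2-(4-methylpent-3-en-1-yl)nona-2,6-dienoate | CC(C)=CCC/C(=C/CC/C(C)=C/CC[C@@]1(C)CC(O)c2cc(O)cc(C)c2O1)C(=O)OC | intermediate
18 | methyl (2Z,6E)-9-[(2S)-6-hydroxy-2,8-dimethyl-2H-chromen-2-yl]-6-methyl-2-(4-methylpent-3-en-1-yl)nona-2,6-dienoate | CC(C)=CCC/C(=C/CC/C(C)=C/CC[C@@]1(C)C=Cc2cc(O)cc(C)c2O1)C(=O)OC | intermediate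
19 | dilithium salt (carboxylate and phenoxide) of 20 | [Li+].[Li+].CC(C)=CCC/C(=C/CC/C(C)=C/CC[C@@]1(C)C=Cc2cc([O-])cc(C)c2O1)C(=O)[O-] | intermediate
20 | (S)-sargachromenol, (2Z,6E)-9-[(2S)-6-hydroxy-2,8-dimethyl-2H-chromen-2-yl]-6-methyl-2-(4-methylpent-3-en-1-yl)nona-2,6-dienoic acid | CC(C)=CCC/C(=C/CC/C(C)=C/CC[C@@]1(C)C=Cc2cc(O)cc(C)c2O1)C(=O)O | target

**Totals**
Total step count: 12. Longest linear sequence: 9 steps (8 → 20, steps 4 to 12).

**Steps most likely to fail, with fallbacks**

Step 7 (Z-selectivity of the α-branched Still–Gennari olefination). The fallback sets out from keto aldehyde 11 and builds the enoate by stereodefined cross-coupling instead of olefination. Ramirez dibromo-olefination (CBr4, PPh3, CH2Cl2, 0 °C; aldehyde-selective) gives (5E)-10,10-dibromo-6-methyldeca-5,9-dien-2-one F1. Bromide 5 is converted with Zn dust and LiCl in THF into (4-methylpent-3-en-1-yl)zinc bromide F2. Negishi trans-selective monoalkylation of F1 with F2 under PdCl2(DPEphos) catalysis replaces only the bromine trans to the chain and gives (5E,9Z)-10-bromo-6,14-dimethylpentadeca-5,9,13-trien-2-one F3. Methoxycarbonylation of F3 (Pd(OAc)2, dppf, CO 1 atm, MeOH, Et3N, 60 °C) proceeds with retention and puts the ester cis to the chain, which comes back to the route at 13.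

Step 8 (Kabbe condensation with the Z-enoate exposed to pyrrolidine). The fallback sets out from keto aldehyde 11 and introduces the enoate only after the ring is made. Aldehyde-selective acetalisation (HC(OMe)3, MeOH, CeCl3·7H2O cat.) gives (5E)-9,9-dimethoxy-6-methylnon-5-en-2-one F4. Kabbe condensation of F4 with 3 (pyrrolidine, MeOH, 45 °C) gives racemic 2-[(3E)-7,7-dimethoxy-4-methylhept-3-en-1-yl]-6-hydroxy-2,8-dimethyl-2,3-dihydro-4H-chromen-4-one F5. Acetal hydrolysis (AcOH/THF/H2O, rt) gives racemic (4E)-7-(6-hydroxy-2,8-dimethyl-4-oxo-3,4-dihydro-2H-chromen-2-yl)-4-methylhept-4-enal F6. Still–Gennari olefination of F6 with carbanion 12 (made from 7; 2.2 equiv to allow for the free phenol) comes back to the route at 15.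

Step 9 (chiral-phase resolution may not give baseline separation or scale). The fallback sets out from racemic 15 and replaces chromatography by a kinetic resolution on the chromene.
- NaBH4 reduction gives the racemic chromanol ester F7, and TsOH dehydration gives the racemic chromene methyl ester F8.
- Ac2O/pyridine gives the racemic 6-acetoxy chromene ester F9.
- Jacobsen–Katsuki epoxidation follows, with N,N'-bis(3,5-di-tert-butylsalicylidene)-1,2-cyclohexanediaminomanganese chloride and NaOCl in CH2Cl2 at 0 °C. The (R,R) or (S,S) catalyst is chosen by a test run so that the (R)-chromene reacts faster, and the reaction is run to about 65–70 % conversion.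
- Ordinary chromatography then separates the unreacted (S)-6-acetoxy chromene ester F10 from the 3,4-epoxide of the (R)-enantiomer F11.
- LiOH hydrolysis of F10 cleaves both the acetate and the methyl ester and comes back to the route at 20.

**Further compounds**
F1 | step 7 | (5E)-10,10-dibromo-6-methyldeca-5,9-dien-2-one | BrC(Br)=CCC/C(C)=C/CCC(C)=O
F2 | step 7 | (4-methylpent-3-en-1-yl)zinc bromide | CC(C)=CCC[Zn]Br
F3 | step 7 | (5E,9Z)-10-bromo-6,14-dimethylpentadeca-5,9,13-trien-2-one | CC(C)=CCC/C(Br)=C/CC/C(C)=C/CCC(C)=O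
F4 | step 8 | (5E)-9,9-dimethoxy-6-methylnon-5-en-2-one | COC(OC)CC/C(C)=C/CCC(C)=O
F5 | step 8 | racemic 2-[(3E)-7,7-dimethoxy-4-methylhept-3-en-1-yl]-6-hydroxy-2,8-dimethyl-2,3-dihydro-4H-chromen-4-one | COC(OC)CC/C(C)=C/CCC1(C)CC(=O)c2cc(O)cc(C)c2O1
F6 | step 8 | racemic (4E)-7-(6-hydroxy-2,8-dimethyl-4-oxo-3,4-dihydro-2H-chromen-2-yl)-4-methylhept-4-enal | O=CCC/C(C)=C/CCC1(C)CC(=O)c2cc(O)cc(C)c2O1
F7 | step 9 | racemic methyl (2Z,6E)-9-(4,6-dihydroxy-2,8-dimethyl-3,4-dihydro-2H-chromen-2-yl)-6-methyl-2-(4-methylpent-3-en-1-yl)nona-2,6-dienoate | CC(C)=CCC/C(=C/CC/C(C)=C/CCC1(C)CC(O)c2cc(O)cc(C)c2O1)C(=O)OC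
F8 | step 9 | racemic methyl (2Z,6E)-9-(6-hydroxy-2,8-dimethyl-2H-chromen-2-yl)-6-methyl-2-(4-methylpent-3-en-1-yl)nona-2,6-dienoate | CC(C)=CCC/C(=C/CC/C(C)=C/CCC1(C)C=Cc2cc(O)cc(C)c2O1)C(=O)OC
F9 | step 9 | racemic methyl (2Z,6E)-9-(6-acetoxy-2,8-dimethyl-2H-chromen-2-yl)-6-methyl-2-(4-methylpent-3-en-1-yl)nona-2,6-dienoate | CC(C)=CCC/C(=C/CC/C(C)=C/CCC1(C)C=Cc2cc(OC(C)=O)cc(C)c2O1)C(=O)OC
F10 | step 9 | methyl (2Z,6E)-9-[(2S)-6-acetoxy-2,8-dimethyl-2H-chromen-2-yl]-6-methyl-2-(4-methylpent-3-en-1-yl)nona-2,6-dienoate | CC(C)=CCC/C(=C/CC/C(C)=C/CC[C@@]1(C)C=Cc2cc(OC(C)=O)cc(C)c2O1)C(=O)OC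
F11 | step 9 | methyl (2Z,6E)-9-[(2R)-6-acetoxy-3,4-epoxy-2,8-dimethyl-3,4-dihydro-2H-chromen-2-yl]-6-methyl-2-(4-methylpent-3-en-1-yl)nona-2,6-dienoate | CC(C)=CCC/C(=C/CC/C(C)=C/CC[C@]1(C)C2OC2c2cc(OC(C)=O)cc(C)c2O1)C(=O)OC
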